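**Plan**
- Retrosynthesis: the 5-OH is carried as OMe. Ring C is cut at O1–C2 and C2–C3 (2'-hydroxychalcone, then aldehyde plus acetophenone), and C4–C4a is cut back to 3,4,5-trimethoxyphenol.
- Ring B is cut at C5'–C6' (6π closure of a dienylketene) and at C1'–C2' (vinyllithium addition to a squarate carbonyl).
- Enabling feature: in ring B the four contiguous oxygen-bearing carbons C2'–C5' are the four carbons of dimethyl squarate, while C1' (bearing C2) and C6'–H are the two carbons of a 1,1-disubstituted vinyl group.
- Forward order: ring B is built first (steps 1–4), ring A comes from the phenol (step 5), the halves are joined by aldol condensation (step 6), ring C closes last (step 7), and the 5-O-methyl group is removed (step 8).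
- Stereochemistry: the target has no stereocentre. The carbinol centre of 6 and the flavanone centre of 15 are racemic and are erased, as is the E geometry of chalcone 14.

Key step: step 3

Remark: flavone numbering is used (O1, C2–C4, C4a, C5–C8, C8a, primed locants for ring B), and cyclobutenone 6 is taken as the racemate.

**Step 1**
Reactants: 1 1,1-dimethoxypropan-2-one (1,1-dimethoxyacetone); 2 2,4,6-tri(propan-2-yl)benzenesulfonohydrazide
Product: 3 N'-[(2E)-1,1-dimethoxypropan-2-ylidene]-2,4,6-tri(propan-2-yl)benzenesulfonohydrazide
Conditions: MeOH, 0 °C to rt, no added acid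
Reagents that add atoms: none
Why: Hydrazone formation at the activated α-keto acetal carbonyl should be fast without acid, methanol makes any acetal exchange degenerate, and the E isomer (sulfonamide nitrogen on the methyl side) is expected to predominate.

**Step 2**
Reactants: 3 the trisylhydrazone; 4 3,4-dimethoxycyclobut-3-ene-1,2-dione (dimethyl squarate)
Product: 6 4-(3,3-dimethoxyprop-1-en-2-yl)-4-hydroxy-2,3-dimethoxycyclobut-2-en-1-one (racemic), via vinyllithium 5 (not isolated)
Conditions: n-BuLi (2.1 equiv), THF, −78 °C, then 0 °C (10 min), recool to −78 °C; cannulate into 4 in THF, −78 °C; aq. NH4Cl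
Reagents that add atoms: none
Why: In this Shapiro reaction of a trisylhydrazone the dianion (deprotonated at N–H and at the methyl group, the only acidic α-position) loses sulfinate and N2 to give the 2-lithioalkene, which adds 1,2 to one of the two equivalent squarate carbonyls at −78 °C to give the tertiary carbinol as an uncontrolled racemate whose centre is erased in step 3.

**Step 3**
Reactants: 6 4-(3,3-dimethoxyprop-1-en-2-yl)-4-hydroxy-2,3-dimethoxycyclobut-2-en-1-one
Product: 9 2-(dimethoxymethyl)-5,6-dimethoxybenzene-1,4-diol, via dienylketene 7 (not isolated), via cyclohexadienone 8 (not isolated)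
Conditions: PhMe (degassed, 0.02 M), 110 °C, Ar; concentrated under Ar and used crude
Reagents that add atoms: none
Why: In this Moore rearrangement, thermal conrotatory 4π opening of the cyclobutenone cleaves C1–C4 and, because the donor hydroxyl at C4 rotates outward, gives dienylketene 7 with the vinyl group cis to the ketene. A 6π electrocyclisation then joins the ketene carbon to the vinyl CH2, forming the C5'–C6' bond and closing ring B as cyclohexadienone 8, which tautomerises to the aromatic hydroquinone. The closest known reaction type is the thermolysis of 4-alkenyl-4-hydroxy-2,3-dialkoxycyclobutenones to 2,3-dialkoxyhydroquinones. Ring B, the only ring formed, closes as a six-membered carbocycle by thermal disrotatory 6π electrocyclisation of the triene made up of the ketene C=C, the former cyclobutene C=C and the vinyl group. No stereocentre is created, and the carbinol centre of 6 becomes the sp2 carbon C2'. The step needs the hydroxyl outward and the vinyl group inward, and ring closure faster than intermolecular ketene capture, which the donor hydroxyl and high dilution in a degassed aprotic solvent should secure; the 1,1-disubstituted vinyl group offers only its CH2 terminus, so C6' carries H and C1' the acetal without regiochemical choice.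

**Step 4**
Reactants: 9 2-(dimethoxymethyl)-5,6-dimethoxybenzene-1,4-diol
Product: 11 2,3,4,5-tetramethoxybenzaldehyde, via tetramethoxy acetal 10 (not isolated)
Conditions: MeI, K2CO3, acetone (degassed), 56 °C, Ar; then 1 M HCl, THF, rt
Reagents that add atoms: methyl iodide, CI; water, O
Why: Williamson O-methylation of both phenoxides is followed by acid-catalysed acetal hydrolysis, which should be fast because the benzylic oxocarbenium ion is stabilised by the ortho and para methoxy groups.

**Step 5**
Reactants: 12 3,4,5-trimethoxyphenol
Product: 13 1-(6-hydroxy-2,3,4-trimethoxyphenyl)ethan-1-one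
Conditions: AcOH, BF3·OEt2 (3 equiv), 90 °C; then H2O
Reagents that add atoms: acetic acid, CC(=O)O
Why: In this BF3-promoted Friedel–Crafts ortho-acylation of a phenol the two ortho positions are equivalent by symmetry and the para position is blocked, so a single hydrogen-bonded hydroxy ketone is expected.

**Step 6**
Reactants: 11 2,3,4,5-tetramethoxybenzaldehyde; 13 1-(6-hydroxy-2,3,4-trimethoxyphenyl)ethan-1-one
Product: 14 (2E)-1-(6-hydroxy-2,3,4-trimethoxyphenyl)-3-(2,3,4,5-tetramethoxyphenyl)prop-2-en-1-one
Conditions: KOH (50% aq.), EtOH, rt; then 1 M HCl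
Reagents that add atoms: none
Why: In this Claisen–Schmidt condensation the non-enolisable aldehyde accepts the acetophenone enolate and the aldol dehydrates to the conjugated enone, whose E geometry is set under thermodynamic control.

**Step 7**
Reactants: 14 the 2'-hydroxychalcone
Product: 16 5,6,7-trimethoxy-2-(2,3,4,5-tetramethoxyphenyl)-4H-chromen-4-one, via flavanone 15 (not isolated)
Conditions: I2 (10 mol%), DMSO, 130 °C
Reagents that add atoms: none
Why: In this iodine-catalysed oxidative cyclisation the phenol adds in conjugate fashion to give the racemic flavanone, α-iodination and loss of HI give the flavone, and DMSO reoxidises HI to I2, so both the alkene geometry and the flavanone centre are erased.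

**Step 8**
Reactants: 16 5,6,7-trimethoxy-2-(2,3,4,5-tetramethoxyphenyl)-4H-chromen-4-one
Product: 17 agecorynin F (5-hydroxy-6,7-dimethoxy-2-(2,3,4,5-tetramethoxyphenyl)-4H-chromen-4-one)
Conditions: BCl3 (1.5 equiv), CH2Cl2, −78 °C to 0 °C; then H2O
Reagents that add atoms: none
Why: In this chelation-directed Lewis acid ether cleavage boron binds between the C4 carbonyl and the peri 5-methoxy oxygen, so chloride should remove only that methyl group, since none of the other six methoxy groups can form the six-membered chelate.

**Compound list**
1 | 1,1-dimethoxypropan-2-one (1,1-dimethoxyacetone) | CC(=O)C(OC)OC | starting material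
2 | 2,4,6-tri(propan-2-yl)benzenesulfonohydrazide | NNS(=O)(=O)c1c(C(C)C)cc(C(C)C)cc1C(C)C | starting material
3 | N'-[(2E)-1,1-dimethoxypropan-2-ylidene]-2,4,6-tri(propan-2-yl)benzenesulfonohydrazide | COC(OC)/C(C)=N/NS(=O)(=O)c1c(C(C)C)cc(C(C)C)cc1C(C)C | intermediate
4 | 3,4-dimethoxycyclobut-3-ene-1,2-dione (dimethyl squarate) | COC1=C(OC)C(=O)C1=O | starting material
5 | (3,3-dimethoxyprop-1-en-2-yl)lithium, formed in the flask | [Li]C(=C)C(OC)OC | intermediate
6 | 4-(3,3-dimethoxyprop-1-en-2-yl)-4-hydroxy-2,3-dimethoxycyclobut-2-en-1-one (racemic) | COC(OC)C(=C)C1(O)C(OC)=C(OC)C1=O | intermediate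
7 | (3Z)-5-(dimethoxymethyl)-4-hydroxy-2,3-dimethoxyhexa-1,3,5-trien-1-one, formed in the flask | O=C=C(OC)/C(OC)=C(/O)C(=C)C(OC)OC | intermediate
8 | 5-(dimethoxymethyl)-4-hydroxy-2,3-dimethoxycyclohexa-2,4-dien-1-one, formed in the flask | O=C1CC(C(OC)OC)=C(O)C(OC)=C1OC | intermediate
9 | 2-(dimethoxymethyl)-5,6-dimethoxybenzene-1,4-diol | COC(OC)c1cc(O)c(OC)c(OC)c1O | intermediate
10 | 1-(dimethoxymethyl)-2,3,4,5-tetramethoxybenzene, formed in the flask | COC(OC)c1cc(OC)c(OC)c(OC)c1OC | intermediate
11 | 2,3,4,5-tetramethoxybenzaldehyde | COc1cc(C=O)c(OC)c(OC)c1OC | intermediate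
12 | 3,4,5-trimethoxyphenol | COc1cc(O)cc(OC)c1OC | starting material
13 | 1-(6-hydroxy-2,3,4-trimethoxyphenyl)ethan-1-one | CC(=O)c1c(O)cc(OC)c(OC)c1OC | intermediate
14 | (2E)-1-(6-hydroxy-2,3,4-trimethoxyphenyl)-3-(2,3,4,5-tetramethoxyphenyl)prop-2-en-1-one | COc1cc(O)c(C(=O)/C=C/c2cc(OC)c(OC)c(OC)c2OC)c(OC)c1OC | intermediate
15 | 5,6,7-trimethoxy-2-(2,3,4,5-tetramethoxyphenyl)-2,3-dihydro-4H-chromen-4-one (racemic), formed in the flask | COc1cc(C2CC(=O)c3c(OC)c(OC)c(OC)cc3O2)c(OC)c(OC)c1OC | intermediate
16 | 5,6,7-trimethoxy-2-(2,3,4,5-tetramethoxyphenyl)-4H-chromen-4-one | COc1cc(-c2cc(=O)c3c(OC)c(OC)c(OC)cc3o2)c(OC)c(OC)c1OC | intermediate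
17 | agecorynin F, 5-hydroxy-6,7-dimethoxy-2-(2,3,4,5-tetramethoxyphenyl)-4H-chromen-4-one | COc1cc(-c2cc(=O)c3c(O)c(OC)c(OC)cc3o2)c(OC)c(OC)c1OC | target

**Step count**
Total steps: 8. Longest linear sequence: 7 steps (1, 2, 3, 4, 6, 7, 8); step 5 is a one-step side branch.

**Steps most likely to fail**

Step 2. The 2-lithioalkene 5 carries an allylic acetal and may lose lithium methoxide by β-elimination while the dianion fragments at 0 °C. Fragmentation may also stay incomplete at temperatures the reagent tolerates, and a second addition to the squarate may compete. The fallback sets out from 1,1-dimethoxyacetone 1 and comes back to the route at carbinol 6. The kinetic lithium enolate of 1 (LiN(iPr)2, THF, −78 °C, deprotonation at the methyl group only) would be trapped with PhNTf2 to give the enol triflate 3,3-dimethoxyprop-1-en-2-yl trifluoromethanesulfonate F1. Coupling with Me6Sn2 under the zerovalent palladium complex Pd(PPh3)4 (LiCl, THF, 60 °C) would give (3,3-dimethoxyprop-1-en-2-yl)trimethylstannane F2. Tin–lithium exchange with MeLi in THF at −78 °C would then deliver vinyllithium 5 without any warming, and addition to squarate 4 at −78 °C gives 6.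

Step 3. The electron-rich hydroquinone may be oxidised by adventitious air, may lose methanol from the acetal next to its hydroxyl on heating, or its phenols may capture the ketene of a second molecule. The fallback sets out from carbinol 6 and comes back at acetal 10. The tertiary hydroxyl would be methylated (MeI, Ag2O, MeCN, rt) to 4-(3,3-dimethoxyprop-1-en-2-yl)-2,3,4-trimethoxycyclobut-2-en-1-one F3. The methoxy group is again a donor that rotates outward, so thermolysis in toluene at 110 °C should pass through the dienylketene (3Z)-5-(dimethoxymethyl)-2,3,4-trimethoxyhexa-1,3,5-trien-1-one F4 and the cyclohexadienone 5-(dimethoxymethyl)-2,3,4-trimethoxycyclohexa-2,4-dien-1-one F5 to the monophenol 5-(dimethoxymethyl)-2,3,4-trimethoxyphenol F6. This phenol already holds the C2' methoxy group, has no hydroxyl next to the acetal and cannot give a quinone. Methylation of its single hydroxyl (MeI, K2CO3, acetone) gives 10, which is hydrolysed as in step 4.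

Step 4. Air oxidation of the hydroquinone dianion may outrun O-methylation, and the C2' hydroxyl, flanked by the acetal carbon and a methoxy group, may be methylated incompletely. The fallback sets out from hydroquinone 9 and comes back at acetal 10. Oxidation is accepted rather than fought: Ag2O in Et2O at rt would convert 9 into the quinone 2-(dimethoxymethyl)-5,6-dimethoxycyclohexa-2,5-diene-1,4-dione F7, which can be purified. Reductive methylation (Na2S2O4, THF/H2O, then Me2SO4, KOH, Bu4NBr) would regenerate the hydroquinone dianion under continuously reducing conditions and methylate it under phase transfer to 10.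

**Further compounds**
F1 | step 2 | 3,3-dimethoxyprop-1-en-2-yl trifluoromethanesulfonate | C=C(OS(=O)(=O)C(F)(F)F)C(OC)OC
F2 | step 2 | (3,3-dimethoxyprop-1-en-2-yl)trimethylstannane | C=C([Sn](C)(C)C)C(OC)OC
F3 | step 3 | 4-(3,3-dimethoxyprop-1-en-2-yl)-2,3,4-trimethoxycyclobut-2-en-1-one (racemic) | COC(OC)C(=C)C1(OC)C(OC)=C(OC)C1=O
F4 | step 3 | (3Z)-5-(dimethoxymethyl)-2,3,4-trimethoxyhexa-1,3,5-trien-1-one | O=C=C(OC)/C(OC)=C(/OC)C(=C)C(OC)OC
F5 | step 3 | 5-(dimethoxymethyl)-2,3,4-trimethoxycyclohexa-2,4-dien-1-one | O=C1CC(C(OC)OC)=C(OC)C(OC)=C1OC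
F6 | step 3 | 5-(dimethoxymethyl)-2,3,4-trimethoxyphenol | COC(OC)c1cc(O)c(OC)c(OC)c1OC
F7 | step 4 | 2-(dimethoxymethyl)-5,6-dimethoxycyclohexa-2,5-diene-1,4-dione | COC(OC)C1=CC(=O)C(OC)=C(OC)C1=O
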